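**Retrosynthetic overview**
- The route rests on the contiguous triad C7(OH)–C8(prenyl)–C8a(O1) of ring A, next to the acyl-bearing C4a. C5–C8 map onto a 4-prenylated 1-amino-3-silyloxybutadiene, and C4a/C8a map onto the enone double bond of ring C.
- After removal of the O7 silyl group, ring A is cut at C4a–C5 and C8–C8a. This gives an enantiopure 5-bromo-2-aryl-2,3-dihydropyran-4-one and the aminosilyloxydiene (Diels–Alder reaction, then loss of Me2NH and HBr).
- Bromopyranone: the chromene ring comes from an aryl 1,1-dimethylpropargyl ether (Claisen cascade). Bromine is placed with NBS before the chromene alkene exists. Ring C and C2 (S) come from a catalytic asymmetric hetero-Diels–Alder reaction.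
- Diene: α′-prenylation of 4-(dimethylamino)but-3-en-2-one, then O-silylation of its enolate.
- Ring order: B (bought), C (step 2), chromene pyran ring (step 4), A (step 7).

Key step: step 7

Assumption: the (S)-BINOL–Ti(IV) catalyst is taken to steer the diene to the Si face of the aryl aldehyde, the sense it shows with other carbon nucleophiles. Both ligand enantiomers are sold, so the antipode is used if the assay of 6 shows the reverse.

**Step 1**
Reactants: 1 4-hydroxybenzaldehyde; 2 3-chloro-3-methylbut-1-yne
Product: 3 4-[(2-methylbut-3-yn-2-yl)oxy]benzaldehyde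
Conditions: K2CO3, KI (cat.), CuI (cat.), DMF, 65 °C
Reagents that add atoms: none
Why: Copper-assisted Williamson-type O-alkylation of a phenoxide with the tertiary propargylic chloride is the standard entry to aryl 1,1-dimethylpropargyl ethers, and the aldehyde is inert to carbonate.

**Step 2**
Reactants: 3 4-[(2-methylbut-3-yn-2-yl)oxy]benzaldehyde; 4 (E)-1-methoxy-3-(trimethylsilyloxy)buta-1,3-diene
Product: 6 (S)-2-{4-[(2-methylbut-3-yn-2-yl)oxy]phenyl}-2,3-dihydro-4H-pyran-4-one, via silylated aldol adduct 5 (not isolated)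
Conditions: (S)-BINOL (20 mol %), Ti(OiPr)4 (10 mol %), 4 Å MS, Et2O, −20 °C; then TFA (cat.), CH2Cl2, 0 °C
Reagents that add atoms: none
Why: BINOL–Ti(IV)-catalysed hetero-Diels–Alder reaction running through a Mukaiyama aldol addition and acid-induced cyclisation with loss of methanol, in which the chiral titanium complex blocks the Re face of the aldehyde so that the diene terminus adds to the Si face and sets C2 as S, while ether and alkyne are spectators.

**Step 3**
Reactants: 6 (S)-2-{4-[(2-methylbut-3-yn-2-yl)oxy]phenyl}-2,3-dihydro-4H-pyran-4-one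
Product: 7 (S)-5-bromo-2-{4-[(2-methylbut-3-yn-2-yl)oxy]phenyl}-2,3-dihydro-4H-pyran-4-one
Conditions: NBS, CH2Cl2, 0 °C, dark
Reagents that add atoms: N-bromosuccinimide, O=C1CCC(=O)N1Br
Why: Electrophilic α-bromination of a vinylogous ester (Br+ adds at the enol-ether carbon C5, then H5 is lost) is placed here because only a terminal alkyne and a hindered aryl ether compete, whereas the electron-rich C3=C4 bond of a finished chromene would take up NBS faster than C5.

**Step 4**
Reactants: 7 (S)-5-bromo-2-{4-[(2-methylbut-3-yn-2-yl)oxy]phenyl}-2,3-dihydro-4H-pyran-4-one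
Product: 9 (S)-5-bromo-2-(2,2-dimethyl-2H-chromen-6-yl)-2,3-dihydro-4H-pyran-4-one, via allenylphenol 8 (not isolated)
Conditions: o-xylene (0.05 M), BHT (cat.), 140 °C, Ar
Reagents that add atoms: none
Why: Aromatic propargyl Claisen rearrangement followed by 1,5-hydrogen shift and oxa-6π electrocyclisation is the standard thermal chromene synthesis, the two ortho positions are equivalent, no reagent is present, and no bond at C2 is touched.

**Step 5**
Reactants: 10 (E)-4-(dimethylamino)but-3-en-2-one; 11 1-bromo-3-methylbut-2-ene (prenyl bromide)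
Product: 12 (E)-1-(dimethylamino)-7-methylocta-1,6-dien-3-one
Conditions: LDA, THF, −78 °C; then 11, −78 → −20 °C
Reagents that add atoms: none
Why: Kinetic α′-deprotonation of the vinylogous amide and SN2 C-alkylation of the cross-conjugated enolate with a reactive allylic bromide puts the chain on the methyl carbon without any regiochemical ambiguity.

**Step 6**
Reactants: 12 (E)-1-(dimethylamino)-7-methylocta-1,6-dien-3-one
Product: 13 (1E,3Z)-3-(tert-butyldimethylsilyloxy)-N,N,7-trimethylocta-1,3,6-trien-1-amine
Conditions: KHMDS, THF, −78 °C; then TBSCl, −78 °C → rt; filtration under Ar, used without chromatography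
Reagents that add atoms: tert-butyldimethylsilyl chloride, CC(C)(C)[Si](C)(C)Cl
Why: O-silylation of the α′-enolate is the standard preparation of 1-amino-3-silyloxydienes, and the silazide base should favour the Z(O)-enolate, which holds the chain trans to the aminovinyl arm so that the diene can reach its s-cis form.

**Step 7**
Reactants: 9 (S)-5-bromo-2-(2,2-dimethyl-2H-chromen-6-yl)-2,3-dihydro-4H-pyran-4-one; 13 (1E,3Z)-3-(tert-butyldimethylsilyloxy)-N,N,7-trimethylocta-1,3,6-trien-1-amine
Product: 15 (S)-7-(tert-butyldimethylsilyloxy)-2-(2,2-dimethyl-2H-chromen-6-yl)-8-(3-methylbut-2-en-1-yl)chroman-4-one, via bicyclic cycloadduct 14 (not isolated)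
Conditions: 13 (2 equiv), PhMe (1 M), 4 Å MS, sealed tube, 80 → 110 °C; then SiO2, CH2Cl2, rt
Reagents that add atoms: none
Why: Proposed new method: the prenyl-bearing diene terminus has the largest HOMO coefficient because both N and the silyloxy oxygen push towards it, so it bonds to C8a (β-carbon of the bromo enone) slightly ahead of the bond from the aminated terminus to C4a, and an asynchronous yet concerted [4+2] cycloaddition (in the limit a Michael–Mannich sequence) gives the cis-fused adduct 14. Ring A is closed in this single event as a six-membered carbocycle by intermolecular [4+2] annulation across C4a=C8a, and it aromatises in the same flask: HBr leaves from C4a/C8a, its proton lands on the C5 amine, and the now doubly allylic ammonium group departs with push from O7 and O1 before H8 is lost, so the by-products pair as dimethylammonium bromide and no outside base is needed. The closest known reaction type is the cycloaddition–aromatisation of 1-amino- or 1-alkoxy-3-silyloxydienes with α-halo enones, haloquinones and 3-acyl- or 3-cyanochromones, whereas a monocyclic 5-halo-2,3-dihydropyran-4-one has not served as the two-carbon partner. No lasting stereocentre is made, since C4a, C5, C8 and C8a of 14 all become sp2, which makes endo/exo and facial selectivity irrelevant, and C2 is only a spectator. The step needs regioselectivity (C8 to C8a, C5 to C4a), which follows from the polarity match between a diene that is nucleophilic at its alkylated end and an enone that is electrophilic at C8a, and it needs ring closure to outrun expulsion of O1 from the developing α-bromo enolate, which the apolar solvent and the concerted character favour, while the unactivated prenyl and chromene alkenes stay out. The medium remains close to neutral, so C3 of 15 is not deprotonated, O1–C2 does not open and the S configuration at C2 is kept.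

**Step 8**
Reactants: 15 (S)-7-(tert-butyldimethylsilyloxy)-2-(2,2-dimethyl-2H-chromen-6-yl)-8-(3-methylbut-2-en-1-yl)chroman-4-one
Product: 16 (S)-7-hydroxy-2-(2,2-dimethyl-2H-chromen-6-yl)-8-(3-methylbut-2-en-1-yl)chroman-4-one (target)
Conditions: TBAF, AcOH (1:1), THF, 0 °C
Reagents that add atoms: none
Why: Fluoride cleavage of an aryl silyl ether, buffered with acetic acid so that no basic fluoride or free phenoxide can start E1cB opening of O1–C2 to the chalcone and racemise C2, with the prenyl and chromene alkenes inert.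

**Compound list**
1 | 4-hydroxybenzaldehyde | O=Cc1ccc(O)cc1 | starting material
2 | 3-chloro-3-methylbut-1-yne | CC(C)(Cl)C#C | starting material
3 | 4-[(2-methylbut-3-yn-2-yl)oxy]benzaldehyde | O=Cc1ccc(OC(C)(C)C#C)cc1 | intermediate
4 | (E)-1-methoxy-3-(trimethylsilyloxy)buta-1,3-diene | CO/C=C/C(=C)O[Si](C)(C)C | starting material
5 | (S,E)-1-methoxy-5-{4-[(2-methylbut-3-yn-2-yl)oxy]phenyl}-5-(trimethylsilyloxy)pent-1-en-3-one | CO/C=C/C(=O)C[C@H](O[Si](C)(C)C)c1ccc(OC(C)(C)C#C)cc1 | intermediate
6 | (S)-2-{4-[(2-methylbut-3-yn-2-yl)oxy]phenyl}-2,3-dihydro-4H-pyran-4-one | O=C1C=CO[C@H](c2ccc(OC(C)(C)C#C)cc2)C1 | intermediate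
7 | (S)-5-bromo-2-{4-[(2-methylbut-3-yn-2-yl)oxy]phenyl}-2,3-dihydro-4H-pyran-4-one | O=C1C(Br)=CO[C@H](c2ccc(OC(C)(C)C#C)cc2)C1 | intermediate
8 | (S)-5-bromo-2-[4-hydroxy-3-(3-methylbuta-1,2-dien-1-yl)phenyl]-2,3-dihydro-4H-pyran-4-one | O=C1C(Br)=CO[C@H](c2ccc(O)c(C=C=C(C)C)c2)C1 | intermediate
9 | (S)-5-bromo-2-(2,2-dimethyl-2H-chromen-6-yl)-2,3-dihydro-4H-pyran-4-one | BrC1=CO[C@H](c2ccc3c(c2)C=CC(C)(C)O3)CC1=O | intermediate
10 | (E)-4-(dimethylamino)but-3-en-2-one | CN(C)/C=C/C(C)=O | starting material
11 | 1-bromo-3-methylbut-2-ene | CC(C)=CCBr | starting material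
12 | (E)-1-(dimethylamino)-7-methylocta-1,6-dien-3-one | CN(C)/C=C/C(=O)CCC=C(C)C | intermediate
13 | (1E,3Z)-3-(tert-butyldimethylsilyloxy)-N,N,7-trimethylocta-1,3,6-trien-1-amine | CN(C)/C=C/C(O[Si](C)(C)C(C)(C)C)=C/CC=C(C)C | intermediate
14 | (2S)-4a-bromo-7-(tert-butyldimethylsilyloxy)-5-(dimethylamino)-2-(2,2-dimethyl-2H-chromen-6-yl)-8-(3-methylbut-2-en-1-yl)-2,3,4a,5,8,8a-hexahydro-4H-chromen-4-one, cis-fused, mixture at C4a/C5/C8/C8a | CN(C)C1C=C(O[Si](C)(C)C(C)(C)C)C(CC=C(C)C)C2O[C@H](c3ccc4c(c3)C=CC(C)(C)O4)CC(=O)C12Br | intermediate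
15 | (S)-7-(tert-butyldimethylsilyloxy)-2-(2,2-dimethyl-2H-chromen-6-yl)-8-(3-methylbut-2-en-1-yl)chroman-4-one | CC(C)=CCc1c(O[Si](C)(C)C(C)(C)C)ccc2c1O[C@H](c1ccc3c(c1)C=CC(C)(C)O3)CC2=O | intermediate
16 | (S)-7-hydroxy-2-(2,2-dimethyl-2H-chromen-6-yl)-8-(3-methylbut-2-en-1-yl)chroman-4-one | CC(C)=CCc1c(O)ccc2c1O[C@H](c1ccc3c(c1)C=CC(C)(C)O3)CC2=O | target

**Total step count:** 8. **Longest linear sequence:** 6 (steps 1, 2, 3, 4, 7, 8).

**Steps most likely to fail**

1. Step 7 (new method).
- What may go wrong: donation from O1 may keep the C4a=C8a bond too electron-rich, so that the diene decays before it adds. The developing enolate may expel O1 instead of closing on the iminium carbon. Liberated amine may open O1–C2 and erode the configuration.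
- Fallback (known chemistry, ring A bought instead of built): it sets out from 3 and 11 and comes back at 16. Aldehyde 3 is heated in o-xylene to 2,2-dimethyl-2H-chromene-6-carbaldehyde F1. Purchased 2,4-dihydroxyacetophenone is C-prenylated between its two oxygens with 11 (aq. KOH) to 1-[2,4-dihydroxy-3-(3-methylbut-2-en-1-yl)phenyl]ethan-1-one F2. Its non-chelated 4-OH is masked (MOMCl, K2CO3, acetone) as 1-[2-hydroxy-4-(methoxymethoxy)-3-(3-methylbut-2-en-1-yl)phenyl]ethan-1-one F3. Claisen–Schmidt condensation of F1 with F3 (KOH, EtOH) should give the (E)-2′-hydroxychalcone F4. Intramolecular oxa-Michael addition (NaOAc, EtOH, reflux) should give the racemic 7-O-MOM flavanone F5, and HCl in MeOH the racemic flavanone F6. Preparative HPLC on a polysaccharide chiral phase then delivers the S enantiomer 16.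

2. Step 4.
- What may go wrong: at 140 °C the bromo enone may degrade. The transient phenol may add to C6 of a second molecule. The p-alkoxybenzylic C2–O1 bond may ionise reversibly, with loss of configuration.
- Fallback: it sets out from 6 and comes back at 15. The Claisen cascade is run on halogen-free 6, whose vinylogous carboxylate is a poorer leaving group, to give (S)-2-(2,2-dimethyl-2H-chromen-6-yl)-2,3-dihydro-4H-pyran-4-one F7. The halogen is then brought in by pyridine-mediated α-iodination of the enone (I2, pyridine, CH2Cl2). Addition of this reagent to the chromene C3=C4 bond is reversible. The product is (S)-2-(2,2-dimethyl-2H-chromen-6-yl)-5-iodo-2,3-dihydro-4H-pyran-4-one F8. F8 takes the place of 9 in step 7 and, through the 4a-iodo cycloadduct F9, should lose HI and dimethylamine to give the same 15.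

3. Step 2.
- What may go wrong: turnover may be slow and facial selectivity poor with the electron-rich p-alkoxy aldehyde. The tertiary propargyl ether may be lost in the TFA stage.
- Fallback (hydrogen-bond organocatalysis with a more reactive diene, no Lewis or protic acid): it sets out from 3 and 10 and comes back at 6. Enaminone 10 is O-silylated (KHMDS, TBSCl) to (E)-3-(tert-butyldimethylsilyloxy)-N,N-dimethylbuta-1,3-dien-1-amine F10. F10 should add to 3 in a concerted hetero-Diels–Alder reaction under catalysis by 1-naphthyl-TADDOL (PhMe, −40 °C, ligand enantiomer chosen for Si-face attack). This gives (2S)-6-(dimethylamino)-4-(tert-butyldimethylsilyloxy)-2-{4-[(2-methylbut-3-yn-2-yl)oxy]phenyl}-3,6-dihydro-2H-pyran F11. Acetyl chloride (CH2Cl2, −78 °C) then strips the amine and the silyl group to give 6.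

**Further compounds**
F1 | step 7 | 2,2-dimethyl-2H-chromene-6-carbaldehyde | O=Cc1ccc2c(c1)C=CC(C)(C)O2
F2 | step 7 | 1-[2,4-dihydroxy-3-(3-methylbut-2-en-1-yl)phenyl]ethan-1-one | CC(=O)c1ccc(O)c(CC=C(C)C)c1O
F3 | step 7 | 1-[2-hydroxy-4-(methoxymethoxy)-3-(3-methylbut-2-en-1-yl)phenyl]ethan-1-one | CC(=O)c1ccc(OCOC)c(CC=C(C)C)c1O
F4 | step 7 | (E)-3-(2,2-dimethyl-2H-chromen-6-yl)-1-[2-hydroxy-4-(methoxymethoxy)-3-(3-methylbut-2-en-1-yl)phenyl]prop-2-en-1-one | O=C(/C=C/c1ccc2c(c1)C=CC(C)(C)O2)c1ccc(OCOC)c(CC=C(C)C)c1O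
F5 | step 7 | racemic 2-(2,2-dimethyl-2H-chromen-6-yl)-7-(methoxymethoxy)-8-(3-methylbut-2-en-1-yl)chroman-4-one | COCOc1ccc2c(c1CC=C(C)C)OC(c1ccc3c(c1)C=CC(C)(C)O3)CC2=O
F6 | step 7 | racemic 7-hydroxy-2-(2,2-dimethyl-2H-chromen-6-yl)-8-(3-methylbut-2-en-1-yl)chroman-4-one | CC(C)=CCc1c(O)ccc2c1OC(c1ccc3c(c1)C=CC(C)(C)O3)CC2=O
F7 | step 4 | (S)-2-(2,2-dimethyl-2H-chromen-6-yl)-2,3-dihydro-4H-pyran-4-one | O=C1C=CO[C@H](c2ccc3c(c2)C=CC(C)(C)O3)C1
F8 | step 4 | (S)-2-(2,2-dimethyl-2H-chromen-6-yl)-5-iodo-2,3-dihydro-4H-pyran-4-one | IC1=CO[C@H](c2ccc3c(c2)C=CC(C)(C)O3)CC1=O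
F9 | step 4 | (2S)-7-(tert-butyldimethylsilyloxy)-5-(dimethylamino)-2-(2,2-dimethyl-2H-chromen-6-yl)-4a-iodo-8-(3-methylbut-2-en-1-yl)-2,3,4a,5,8,8a-hexahydro-4H-chromen-4-one | CN(C)C1C=C(O[Si](C)(C)C(C)(C)C)C(CC=C(C)C)C2O[C@H](c3ccc4c(c3)C=CC(C)(C)O4)CC(=O)C12I
F10 | step 2 | (E)-3-(tert-butyldimethylsilyloxy)-N,N-dimethylbuta-1,3-dien-1-amine | CN(C)/C=C/C(=C)O[Si](C)(C)C(C)(C)C
F11 | step 2 | (2S)-6-(dimethylamino)-4-(tert-butyldimethylsilyloxy)-2-{4-[(2-methylbut-3-yn-2-yl)oxy]phenyl}-3,6-dihydro-2H-pyran | CN(C)C1C=C(O[Si](C)(C)C(C)(C)C)C[C@@H](c2ccc(OC(C)(C)C#C)cc2)O1
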